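**Retrosynthetic overview** (ent-gibberellane numbering)
1. Feature: ring A (C1–C5, C10) holds quaternary C4 (C18 methyl, C19 carboxyl) and quaternary C10 (C20 carboxyl) on either side of the C5 methine. It is cis-fused along C5–C10 to cyclopentane ring B (C5, C6, C8, C9, C10), so the three contiguous centres fit one cyclohexene-forming [4+2].
2. Key disconnection: C5–C10 and C3–C4, by an intramolecular Diels–Alder reaction. The diene is a Z-dienoate on C9 (C10=C1–C2=C3, C20 ester on the inside position); the dienophile is a Z-enoate (C5=C4) on the C6 arm of C8. Rings A and B close together.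
3. Precursor: a bicyclo[3.2.1]octan-16-one (rings C and D). C7 travels as CH2OBn, because a C6 ester would make C6–H a glutaconate-type acid next to the Z-enoate. C19 and C20 travel as 2-(trimethylsilyl)ethyl esters.
4. Ring order: ring C by enamine Michael addition and aldol condensation, followed by two conjugate additions that build C8. Ring D by ketyl–alkyne closure, with C16=C17 kept as a masked ketone until ozonolysis. Then rings A and B.
5. End game: hydrogenation, oxidation and methylation of C7, Wittig methylenation at C16, global fluoride deprotection.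

Key step: step 22

Assumption: the stereodescriptors of the given SMILES are taken literally, so H5 and the C20 carboxyl are cis (cis A/B fusion) and C1 is syn to C11.
Abbreviations: TMSE = 2-(trimethylsilyl)ethyl; TBS = tert-butyldimethylsilyl; Bn = benzyl; Tf = trifluoromethanesulfonyl.

Step 1
Reactants: 1 pent-4-enoic acid; 2 2-(trimethylsilyl)ethanol
Product: 3 TMSE pent-4-enoate
Conditions: DCC, DMAP (cat.), CH2Cl2, 0 °C → rt
Reagents that add atoms: 2-(trimethylsilyl)ethanol 2, C[Si](C)(C)CCO
Why: Steglich esterification of an unhindered acid with a primary alcohol is routine and installs the fluoride-labile ester that will protect C20 to the end.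

Step 2
Reactants: 3 TMSE pent-4-enoate
Product: 4 TMSE 4-oxobutanoate
Conditions: O3, CH2Cl2, −78 °C; PPh3, −78 °C → rt
Reagents that add atoms: ozone, [O-][O+]=O
Why: Ozonolysis with reductive work-up cleaves the only alkene to the aldehyde carbon that becomes C8, and the ester is inert to ozone.

Step 3
Reactants: 4 TMSE 4-oxobutanoate; 5 methyl vinyl ketone
Product: 6 TMSE (3S)-3-formyl-6-oxoheptanoate
Conditions: (S)-2-[methoxy(diphenyl)methyl]pyrrolidine (5 mol %), ethyl 3,4-dihydroxybenzoate (20 mol %), neat, 4 °C
Reagents that add atoms: methyl vinyl ketone 5, C=CC(C)=O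
Why: In this enamine-catalysed asymmetric Michael addition the diphenyl(methoxy)methyl group shields one face of the E-enamine of 4, so the enone is attacked from the open face and C9 is set as S.

Step 4
Reactants: 6 TMSE (3S)-3-formyl-6-oxoheptanoate
Product: 7 TMSE [(1S)-4-oxocyclohex-2-en-1-yl]acetate (ring C: C13 ketone, C14=C8, C10–C20 side chain on C9)
Conditions: TsOH·H2O (5 mol %), toluene, 80 °C, water separator
Reagents that add atoms: none
Why: Intramolecular aldol condensation of the 1,5-keto aldehyde (methyl carbon C14 onto aldehyde C8) closes the six-membered ring quickly, and no bond to C9 is broken.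

Step 5
Reactants: 8 tert-butyl acetate
Product: 9 1-tert-butoxy-1-(tert-butyldimethylsilyloxy)ethene
Conditions: LiN(iPr)2, THF, −78 °C; TBSCl, DMPU, −78 °C → rt
Reagents that add atoms: tert-butyldimethylsilyl chloride, CC(C)(C)[Si](C)(C)Cl
Why: O-silylation of the kinetic ester enolate is the standard way to a ketene silyl acetal.

Step 6
Reactants: 7 enone; 9 ketene silyl acetal
Product: 10 trans silyl enol ether (C13(OTBS)=C14, CH2CO2tBu on C8, CH2CO2TMSE on C9)
Conditions: TBSOTf (5 mol %), CH2Cl2, −78 °C
Reagents that add atoms: 1-tert-butoxy-1-(tert-butyldimethylsilyloxy)ethene 9, C=C(OC(C)(C)C)O[Si](C)(C)C(C)(C)C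
Why: The Mukaiyama–Michael addition brings C6–C5 to C8 anti to the C9 side chain (this C8 centre is erased in step 7), and silyl transfer leaves the regiodefined enol ether that the next step needs.

Step 7
Reactants: 10 silyl enol ether
Product: 11 3,4-disubstituted cyclohex-2-enone (C8 bears CH2CO2tBu, C9 bears CH2CO2TMSE)
Conditions: Pd(OAc)2 (1.1 equiv), MeCN, rt
Reagents that add atoms: none
Why: Saegusa–Ito oxidation turns the C13=C14 enol ether into the C14=C8 enone under neutral conditions, so the γ-stereocentre C9 is not enolised.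

Step 8
Reactants: 11 enone; 12 allenyltributylstannane
Product: 13 cyclohexanone with quaternary C8 (propargyl C15–C17 trans to the C9 side chain, CH2CO2tBu cis to it)
Conditions: TiCl4 (2.2 equiv), CH2Cl2, −78 °C; then 12 (2 equiv), −78 °C; aq. NaHCO3
Reagents that add atoms: allenyltributylstannane 12, C=C=C[Sn](CCCC)(CCCC)CCCC
Why: In this Lewis-acid-mediated conjugate propargylation (SE2' transfer, same type as the Hosomi–Sakurai reaction) A(1,2) strain with the C8 substituent holds the C9 side chain pseudoaxial, so the stannane attacks anti to it and places C15 trans and C6 cis to C10.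

Step 9
Reactants: 13 propargyl ketone
Product: 14 bicyclo[3.2.1]octane alcohol (rings C and D: C13–OH, C16=C17H2, C8–CH2CO2tBu, C9–CH2CO2TMSE)
Conditions: SmI2 (3 equiv), HMPA, t-BuOH, THF, 0 °C → rt
Reagents that add atoms: none
Why: The reductive ketyl–alkyne cyclisation (5-exo-dig attack of the C13 ketyl on C16) is a proven entry to 1-hydroxy-7-methylenebicyclo[3.2.1]octanes; the one-atom bridge fixes C13 relative to C8, and both esters are inert.

Step 10
Reactants: 14 bicyclic alcohol
Product: 16 C13 TBS ether bearing the free C8 acetic acid arm, via bis-silylated silyl ester 15 (not isolated)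
Conditions: TBSOTf (3.5 equiv), 2,6-lutidine (5 equiv), CH2Cl2, 0 °C → rt; then aq. citric acid, THF, rt
Reagents that add atoms: tert-butyldimethylsilyl triflate, CC(C)(C)[Si](C)(C)OS(=O)(=O)C(F)(F)F
Why: The silyl triflate silylates the hindered tertiary alcohol and also converts the tert-butyl ester into a silyl ester with loss of isobutene; the silyl ester alone hydrolyses on work-up, so the two acetate arms become different.

Step 11
Reactants: 16 acid; 17 (R)-4-benzyl-1,3-oxazolidin-2-one
Product: 19 N-acyl oxazolidinone of the C6–C5 arm, via mixed pivalic anhydride 18 (not isolated)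
Conditions: pivaloyl chloride, Et3N, THF, −20 °C; then LiCl, 17, −20 °C → rt
Reagents that add atoms: (R)-4-benzyl-1,3-oxazolidin-2-one 17, O=C1OC[C@@H](Cc2ccccc2)N1
Why: In this acylation through the mixed anhydride the oxazolidinone attacks the less hindered acyl group, and the resulting imide can be enolised selectively beside the TMSE ester.

Step 12
Reactants: 19 imide; 20 benzyl chloromethyl ether
Product: 21 C6-alkylated imide (C6 bears CH2OBn = C7)
Conditions: TiCl4 (1.05 equiv), iPr2NEt (1.1 equiv), CH2Cl2, 0 °C; then 20 (2 equiv), 0 °C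
Reagents that add atoms: benzyl chloromethyl ether 20, ClCOCc1ccccc1
Why: In this Evans alkylation soft enolisation touches only the chelating imide, and the R auxiliary blocks one face of the chelated Z-enolate, so C6 is set under reagent control; the carbon added is C7, kept as an ether because an α-formyl ester at C6 would not survive olefination.

Step 13
Reactants: 21 alkylated imide
Product: 22 primary alcohol (C5H2OH on C6)
Conditions: NaBH4 (4 equiv), THF/H2O 4:1, 0 °C → rt
Reagents that add atoms: none
Why: Borohydride cleaves the activated exocyclic imide carbonyl to the alcohol and releases the auxiliary without touching the TMSE ester, and C6 keeps its configuration because no enolate is formed.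

Step 14
Reactants: 22 alcohol; 23 ethyl formate
Product: 24 hydroxymethylene ester (C10=C1H–OH, chelated Z-enol of the α-formyl ester)
Conditions: LiN(iPr)2 (3.2 equiv), THF, −78 °C; 23 (6 equiv), −78 → −20 °C; AcOH
Reagents that add atoms: ethyl formate 23, CCOC=O
Why: This crossed Claisen formylation works because, after the hydroxyl, C10H2 is the only site that the amide base can deprotonate (ether, silyl ether and exocyclic alkene are inert), so C1 is introduced cleanly.

Step 15
Reactants: 24 hydroxymethylene ester
Product: 25 Z-enol triflate (OTf on C1 cis to the C20 ester)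
Conditions: LiN(SiMe3)2 (1.0 equiv), THF, −78 °C; PhNTf2 (1.05 equiv), −78 → 0 °C
Reagents that add atoms: N-phenylbis(trifluoromethanesulfonimide), O=S(=O)(N(c1ccccc1)S(=O)(=O)C(F)(F)F)C(F)(F)F
Why: One equivalent of base removes only the acidic enol proton; lithium chelation and the bulk of C9 both hold the enolate oxygen cis to the ester, so O-sulfonylation fixes the Z geometry, and the neutral primary alcohol does not react with this mild triflating agent.

Step 16
Reactants: 25 enol triflate
Product: 26 C16 ketone
Conditions: O3, CH2Cl2, −78 °C, stopped when 25 is consumed; PPh3, −78 °C → rt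
Reagents that add atoms: ozone, [O-][O+]=O
Why: Ozonolysis is chemoselective because the 1,1-disubstituted C16=C17 alkene is the only electron-rich π bond, whereas the β-sulfonyloxy acrylate is strongly deactivated; the ketone is unmasked only after all strong-base steps are over.

Step 17
Reactants: 26 ketone triflate; 27 tributyl(vinyl)stannane
Product: 28 Z-dienoate (C10=C1–C2=C3, vinyl cis to the C20 ester, C9 trans to C2)
Conditions: Pd(PPh3)4 (5 mol %), LiCl (3 equiv), THF, 50 °C
Reagents that add atoms: tributyl(vinyl)stannane 27, C=C[Sn](CCCC)(CCCC)CCCC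
Why: Stille coupling of an activated alkenyl triflate proceeds with retention of geometry under neutral conditions that spare the ketone, the free alcohol and the esters.

Step 18
Reactants: 28 dienoate alcohol
Product: 29 aldehyde (C5HO on C6)
Conditions: Dess–Martin periodinane, CH2Cl2, 0 °C → rt
Reagents that add atoms: none
Why: Dess–Martin oxidation of the only hydroxyl group gives the α-branched aldehyde under non-basic conditions, so C6 is not epimerised and benzyl alcohol is not eliminated.

Step 19
Reactants: 30 2-bromopropanoyl bromide; 2 2-(trimethylsilyl)ethanol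
Product: 31 TMSE 2-bromopropanoate
Conditions: pyridine, CH2Cl2, 0 °C
Reagents that add atoms: 2-(trimethylsilyl)ethanol 2, C[Si](C)(C)CCO
Why: Acylation of a primary alcohol by an acyl bromide is fast and leaves the secondary bromide in place.

Step 20
Reactants: 31 TMSE 2-bromopropanoate; 32 diphenyl phosphite
Product: 33 TMSE 2-(diphenoxyphosphoryl)propanoate
Conditions: Et3N, CH2Cl2, 0 °C → rt
Reagents that add atoms: diphenyl phosphite 32, O=[PH](Oc1ccccc1)Oc1ccccc1
Why: Michaelis–Becker-type P-alkylation of the phosphite anion by the activated α-bromo ester gives the diaryl phosphonate needed for Z-selective olefination.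

Step 21
Reactants: 29 aldehyde; 33 diaryl phosphonate
Product: 34 triene (Z-enoate C5=C4 on the C6 arm, Z-dienoate on C9)
Conditions: NaH (1.1 equiv), 33 (1.15 equiv), THF, 0 °C; then 29, −78 → −20 °C
Reagents that add atoms: TMSE 2-(diphenoxyphosphoryl)propanoate 33, CC(C(=O)OCC[Si](C)(C)C)P(=O)(Oc1ccccc1)Oc1ccccc1
Why: In this Z-selective Horner–Wadsworth–Emmons reaction (Ando-type diaryl phosphonate) fast, irreversible collapse of the erythro adduct puts the C19 ester cis to C6; the stabilised anion reacts with the aldehyde at low temperature and neither enolises the C16 ketone nor epimerises C6.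

Step 22
Reactants: 34 triene
Product: 35 tetracyclic cycloadduct (rings A–D, C1=C2 alkene, C16 ketone)
Conditions: toluene (0.005 M), BHT (10 mol %), base-washed and silylated sealed tube, 150–170 °C
Reagents that add atoms: none
Why: This is a concerted, suprafacial thermal [4+2] cycloaddition (type 1 intramolecular Diels–Alder reaction of a 1,3,8-nonatriene, a known route to cis-hydrindenes) between the s-cis diene C10=C1–C2=C3 and the Z-enoate C5=C4, forming C5–C10 and C3–C4. Ring A closes as the six-membered cycloadduct ring and ring B as a five-membered ring across the three-atom tether C9–C8–C6, the only regiochemistry this short tether allows. Because the C20 ester fills the inside position at C10, only H5 can lie beneath it, so C6 and the C19 ester cis to it take the endo positions; this fixes the cis C5–C10 fusion (C20 cis to H5) and, through the Z geometry of the enoate, C4 (C18 on the face of H5 and C20, C19 on the face of C6). The tether stereocentres together choose the diene face: at C9 the small H9 eclipses the C10–C20 bond (least A(1,2) strain) and turns C11 to the diene face remote from the dienophile, and at C6 it is H6 that points at C1 while CH2OBn points outward, so C1 ends syn to C11, C20 anti to C11 and C4 anti to C7, as in 42. The reverse diene geometry (C9 inside) is avoided on purpose, because it could react only with H9 in the diene cleft, which would invert C10 relative to C9 and open a [1,5]-hydrogen shift from C9. The step needs intramolecular over intermolecular reaction and intact alkene geometries, which high dilution, a radical inhibitor, base-free glass and the absence of an acidic C6–H (C7 is an ether) should secure.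

Step 23
Reactants: 35 cycloadduct
Product: 36 saturated primary alcohol (C7H2OH)
Conditions: H2 (1 atm), Pd(OH)2/C, EtOAc, rt
Reagents that add atoms: none
Why: One catalytic hydrogenation saturates the cis-disubstituted C1=C2 alkene (no new stereocentre) and cleaves the benzyl ether, which is why C16 is a ketone and not a methylene group at this stage.

Step 24
Reactants: 36 alcohol
Product: 37 C7 carboxylic acid
Conditions: TEMPO (20 mol %), PhI(OAc)2 (2.5 equiv), MeCN/H2O 1:1, rt
Reagents that add atoms: water, O
Why: Oxoammonium oxidation takes the only free alcohol through the aldehyde hydrate to the acid under near-neutral conditions, and C7 already sits anti to C4, so no drift at C6 is expected.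

Step 25
Reactants: 37 acid; 38 (trimethylsilyl)diazomethane
Product: 39 C7 methyl ester
Conditions: toluene/MeOH 4:1, 0 °C
Reagents that add atoms: (trimethylsilyl)diazomethane 38, C[Si](C)(C)C=[N+]=[N-]
Why: O-methylation of the single free carboxylic acid by the diazoalkane is selective by construction, because C19 and C20 are still TMSE esters.

Step 26
Reactants: 39 ketone; 40 methyltriphenylphosphonium bromide
Product: 41 16-methylene compound
Conditions: 40 (5 equiv), KOtBu (4.5 equiv), THF, 0 → 40 °C
Reagents that add atoms: methyltriphenylphosphonium bromide 40, C[P+](c1ccccc1)(c1ccccc1)c1ccccc1.[Br-]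
Why: Wittig methylenation of 13-O-protected 16-ketones of this bicyclo[3.2.1]octane type is well established; the silyl ether blocks α-ketol rearrangement, and all three carboxyl groups are masked as esters.

Step 27
Reactants: 41 fully protected compound
Product: 42 target CNP0285449.1
Conditions: Bu4NF (8 equiv), THF, rt → 40 °C; AcOH, aqueous work-up at pH 4–5
Reagents that add atoms: none
Why: Fluoride attacks silicon and not the hindered acyl carbons, so both TMSE esters fragment (ethene, Me3SiF) and the C13 silyl ether falls in one operation; the methyl ester stays, and no strong acid meets the acid-sensitive 13-hydroxy-16-ene unit.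

**Compound list**
1 | pent-4-enoic acid | C=CCCC(=O)O | starting material
2 | 2-(trimethylsilyl)ethanol | C[Si](C)(C)CCO | starting material
3 | TMSE pent-4-enoate | C=CCCC(=O)OCC[Si](C)(C)C | intermediate
4 | TMSE 4-oxobutanoate | O=CCCC(=O)OCC[Si](C)(C)C | intermediate
5 | methyl vinyl ketone | C=CC(C)=O | starting material
6 | TMSE (3S)-3-formyl-6-oxoheptanoate | O=C[C@H](CC(=O)OCC[Si](C)(C)C)CCC(C)=O | intermediate
7 | TMSE [(1S)-4-oxocyclohex-2-en-1-yl]acetate | O=C1C=C[C@H](CC(=O)OCC[Si](C)(C)C)CC1 | intermediate
8 | tert-butyl acetate | CC(=O)OC(C)(C)C | starting material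
9 | 1-tert-butoxy-1-(tert-butyldimethylsilyloxy)ethene | C=C(OC(C)(C)C)O[Si](C)(C)C(C)(C)C | intermediate
10 | trans silyl enol ether (C13(OTBS)=C14; C8–CH2CO2tBu; C9–CH2CO2TMSE) | CC(C)(C)[Si](C)(C)OC1=C[C@@H](CC(=O)OC(C)(C)C)[C@H](CC(=O)OCC[Si](C)(C)C)CC1 | intermediate
11 | 3-(tert-butoxycarbonylmethyl)-4-(TMSE-oxycarbonylmethyl)cyclohex-2-enone | O=C1C=C(CC(=O)OC(C)(C)C)[C@H](CC(=O)OCC[Si](C)(C)C)CC1 | intermediate
12 | allenyltributylstannane | C=C=C[Sn](CCCC)(CCCC)CCCC | starting material
13 | cyclohexanone with quaternary C8 (propargyl trans, CH2CO2tBu cis to the C9 side chain) | O=C1C[C@](CC#C)(CC(=O)OC(C)(C)C)[C@H](CC(=O)OCC[Si](C)(C)C)CC1 | intermediate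
14 | bicyclo[3.2.1]octane alcohol (C13–OH, C16=CH2) | C=C1C[C@]2(CC(=O)OC(C)(C)C)C[C@@]1(O)CC[C@H]2CC(=O)OCC[Si](C)(C)C | intermediate
15 | C13 TBS ether, TBS ester of the C8 acetic acid arm | C=C1C[C@]2(CC(=O)O[Si](C)(C)C(C)(C)C)C[C@@]1(O[Si](C)(C)C(C)(C)C)CC[C@H]2CC(=O)OCC[Si](C)(C)C | intermediate
16 | C13 TBS ether, free C8 acetic acid arm | C=C1C[C@]2(CC(=O)O)C[C@@]1(O[Si](C)(C)C(C)(C)C)CC[C@H]2CC(=O)OCC[Si](C)(C)C | intermediate
17 | (R)-4-benzyl-1,3-oxazolidin-2-one | O=C1OC[C@@H](Cc2ccccc2)N1 | starting material
18 | mixed pivalic anhydride of 16 | C=C1C[C@]2(CC(=O)OC(=O)C(C)(C)C)C[C@@]1(O[Si](C)(C)C(C)(C)C)CC[C@H]2CC(=O)OCC[Si](C)(C)C | intermediate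
19 | N-acyl oxazolidinone of the C6–C5 arm | C=C1C[C@]2(CC(=O)N3[C@H](Cc4ccccc4)COC3=O)C[C@@]1(O[Si](C)(C)C(C)(C)C)CC[C@H]2CC(=O)OCC[Si](C)(C)C | intermediate
20 | benzyl chloromethyl ether | ClCOCc1ccccc1 | starting material
21 | C6-(benzyloxymethyl) imide | C=C1C[C@]2([C@@H](COCc3ccccc3)C(=O)N3[C@H](Cc4ccccc4)COC3=O)C[C@@]1(O[Si](C)(C)C(C)(C)C)CC[C@H]2CC(=O)OCC[Si](C)(C)C | intermediate
22 | primary alcohol (C6 bears CH2OBn and CH2OH) | C=C1C[C@]2([C@@H](COCc3ccccc3)CO)C[C@@]1(O[Si](C)(C)C(C)(C)C)CC[C@H]2CC(=O)OCC[Si](C)(C)C | intermediate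
23 | ethyl formate | CCOC=O | starting material
24 | Z-hydroxymethylene ester at C10 | C=C1C[C@]2([C@@H](COCc3ccccc3)CO)C[C@@]1(O[Si](C)(C)C(C)(C)C)CC[C@H]2/C(C(=O)OCC[Si](C)(C)C)=C/O | intermediate
25 | Z-enol triflate | C=C1C[C@]2([C@@H](COCc3ccccc3)CO)C[C@@]1(O[Si](C)(C)C(C)(C)C)CC[C@H]2/C(C(=O)OCC[Si](C)(C)C)=C/OS(=O)(=O)C(F)(F)F | intermediate
26 | C16 ketone, Z-enol triflate | O=C1C[C@]2([C@@H](COCc3ccccc3)CO)C[C@@]1(O[Si](C)(C)C(C)(C)C)CC[C@H]2/C(C(=O)OCC[Si](C)(C)C)=C/OS(=O)(=O)C(F)(F)F | intermediate
27 | tributyl(vinyl)stannane | C=C[Sn](CCCC)(CCCC)CCCC | starting material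
28 | Z-dienoate alcohol | O=C1C[C@]2([C@@H](COCc3ccccc3)CO)C[C@@]1(O[Si](C)(C)C(C)(C)C)CC[C@H]2/C(C(=O)OCC[Si](C)(C)C)=C/C=C | intermediate
29 | Z-dienoate aldehyde | O=C1C[C@]2([C@@H](COCc3ccccc3)C=O)C[C@@]1(O[Si](C)(C)C(C)(C)C)CC[C@H]2/C(C(=O)OCC[Si](C)(C)C)=C/C=C | intermediate
30 | 2-bromopropanoyl bromide | CC(Br)C(=O)Br | starting material
31 | TMSE 2-bromopropanoate | CC(Br)C(=O)OCC[Si](C)(C)C | intermediate
32 | diphenyl phosphite | O=[PH](Oc1ccccc1)Oc1ccccc1 | starting material
33 | TMSE 2-(diphenoxyphosphoryl)propanoate | CC(C(=O)OCC[Si](C)(C)C)P(=O)(Oc1ccccc1)Oc1ccccc1 | intermediate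
34 | triene, Diels–Alder precursor (Z-enoate on the C6 arm, Z-dienoate on C9) | O=C1C[C@]2([C@@H](COCc3ccccc3)/C=C(/C)C(=O)OCC[Si](C)(C)C)C[C@@]1(O[Si](C)(C)C(C)(C)C)CC[C@H]2/C(C(=O)OCC[Si](C)(C)C)=C/C=C | intermediate
35 | tetracyclic C16 ketone with C1=C2 alkene, bis-TMSE ester, C7 benzyl ether | O=C1C[C@]23C[C@@]1(O[Si](C)(C)C(C)(C)C)CC[C@H]2[C@@]1(C(=O)OCC[Si](C)(C)C)C=CC[C@@](C)(C(=O)OCC[Si](C)(C)C)[C@H]1[C@@H]3COCc1ccccc1 | intermediate
36 | saturated tetracycle, C7H2OH | O=C1C[C@]23C[C@@]1(O[Si](C)(C)C(C)(C)C)CC[C@H]2[C@@]1(C(=O)OCC[Si](C)(C)C)CCC[C@@](C)(C(=O)OCC[Si](C)(C)C)[C@H]1[C@@H]3CO | intermediate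
37 | C7 carboxylic acid | O=C1C[C@]23C[C@@]1(O[Si](C)(C)C(C)(C)C)CC[C@H]2[C@@]1(C(=O)OCC[Si](C)(C)C)CCC[C@@](C)(C(=O)OCC[Si](C)(C)C)[C@H]1[C@@H]3C(=O)O | intermediate
38 | (trimethylsilyl)diazomethane | C[Si](C)(C)C=[N+]=[N-] | starting material
39 | C7 methyl ester, C16 ketone | O=C1C[C@]23C[C@@]1(O[Si](C)(C)C(C)(C)C)CC[C@H]2[C@@]1(C(=O)OCC[Si](C)(C)C)CCC[C@@](C)(C(=O)OCC[Si](C)(C)C)[C@H]1[C@@H]3C(=O)OC | intermediate
40 | methyltriphenylphosphonium bromide | C[P+](c1ccccc1)(c1ccccc1)c1ccccc1.[Br-] | starting material
41 | 16-methylene compound, fully protected | C=C1C[C@]23C[C@@]1(O[Si](C)(C)C(C)(C)C)CC[C@H]2[C@@]1(C(=O)OCC[Si](C)(C)C)CCC[C@@](C)(C(=O)OCC[Si](C)(C)C)[C@H]1[C@@H]3C(=O)OC | intermediate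
42 | CNP0285449.1 | C=C1C[C@]23C[C@@]1(O)CC[C@H]2[C@@]1(C(=O)O)CCC[C@@](C)(C(=O)O)[C@H]1[C@@H]3C(=O)OC | target

Total step count: 27. Longest linear sequence: 24 steps (1–4, 6–18, 21–27).

**Steps most likely to fail**

Step 22. Both partners are acceptor-substituted and heavily substituted, so the cycloaddition may be so slow that oligomerisation or thermal breakdown overtakes it. The fallback gives the dienophile a stronger and smaller acceptor. It sets out from aldehyde 29.
- Diphenyl phosphite 32 and tert-butyl 2-bromopropanoate (Et3N) give tert-butyl 2-(diphenoxyphosphoryl)propanoate F1.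
- Z-selective olefination of 29 with it gives the tert-butyl Z-enoate triene F2.
- TMSOTf/2,6-lutidine followed by water frees the Z-enoic acid triene F3.
- Neutral chlorination with 1-chloro-N,N,2-trimethylprop-1-en-1-amine gives the Z-enoyl chloride triene F4.
- Its lower LUMO should let the same cycloaddition run well below the temperature of step 22, giving the cycloadduct acid chloride F5.
- Esterification with 2 (Et3N, DMAP) returns to 35.

Step 8. Transfer of the propargyl group to the fully substituted β-carbon may lose out to 1,2-addition or to protodestannylation of the reagent. The fallback builds the alkyne in stages and sets out from enone 11.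
- Hosomi–Sakurai allylation (allyltrimethylsilane, TiCl4, CH2Cl2, −78 °C), which is reliable for quaternary centres and should show the same anti selectivity, gives the allyl ketone F6.
- Ozonolysis (O3; PPh3) gives the keto aldehyde F7.
- Ohira–Bestmann homologation (dimethyl (1-diazo-2-oxopropyl)phosphonate, K2CO3, MeOH) converts only the aldehyde into the terminal alkyne and returns to 13.

Step 12. Alkylation of an enolate next to quaternary C8 may be sluggish. The neighbouring stereocentres may erode auxiliary control, and the oxocarbenium electrophile may attack the exocyclic alkene. The fallback moves the C6–C7 bond formation to enamine catalysis and sets out from acid 16.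
- Isobutyl chloroformate/N-methylmorpholine followed by NaBH4 gives the primary alcohol F8.
- Dess–Martin oxidation gives the aldehyde F9.
- α-Hydroxymethylation with aqueous formaldehyde under (R)-α,α-diphenylprolinol trimethylsilyl ether sets C6 under catalyst control and gives the β-hydroxy aldehyde F10.
- Benzyl 2,2,2-trichloroacetimidate with catalytic TfOH gives the benzyl ether aldehyde F11.
- NaBH4 reduction returns to alcohol 22, which also bypasses step 13.

**Further compounds**
F1 | step 22 | tert-butyl 2-(diphenoxyphosphoryl)propanoate | CC(C(=O)OC(C)(C)C)P(=O)(Oc1ccccc1)Oc1ccccc1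
F2 | step 22 | tert-butyl Z-enoate triene | O=C1C[C@]2([C@@H](COCc3ccccc3)/C=C(/C)C(=O)OC(C)(C)C)C[C@@]1(O[Si](C)(C)C(C)(C)C)CC[C@H]2/C(C(=O)OCC[Si](C)(C)C)=C/C=C
F3 | step 22 | Z-enoic acid triene | O=C1C[C@]2([C@@H](COCc3ccccc3)/C=C(/C)C(=O)O)C[C@@]1(O[Si](C)(C)C(C)(C)C)CC[C@H]2/C(C(=O)OCC[Si](C)(C)C)=C/C=C
F4 | step 22 | Z-enoyl chloride triene | O=C1C[C@]2([C@@H](COCc3ccccc3)/C=C(/C)C(=O)Cl)C[C@@]1(O[Si](C)(C)C(C)(C)C)CC[C@H]2/C(C(=O)OCC[Si](C)(C)C)=C/C=C
F5 | step 22 | cycloadduct acid chloride (C19 = COCl) | O=C1C[C@]23C[C@@]1(O[Si](C)(C)C(C)(C)C)CC[C@H]2[C@@]1(C(=O)OCC[Si](C)(C)C)C=CC[C@@](C)(C(=O)Cl)[C@H]1[C@@H]3COCc1ccccc1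
F6 | step 8 | allyl ketone with quaternary C8 | O=C1C[C@](CC=C)(CC(=O)OC(C)(C)C)[C@H](CC(=O)OCC[Si](C)(C)C)CC1
F7 | step 8 | keto aldehyde (C16HO) | O=C1C[C@](CC=O)(CC(=O)OC(C)(C)C)[C@H](CC(=O)OCC[Si](C)(C)C)CC1
F8 | step 12 | primary alcohol (C8–CH2CH2OH) | C=C1C[C@]2(CCO)C[C@@]1(O[Si](C)(C)C(C)(C)C)CC[C@H]2CC(=O)OCC[Si](C)(C)C
F9 | step 12 | aldehyde (C8–CH2CHO) | C=C1C[C@]2(CC=O)C[C@@]1(O[Si](C)(C)C(C)(C)C)CC[C@H]2CC(=O)OCC[Si](C)(C)C
F10 | step 12 | β-hydroxy aldehyde (C6 bears CH2OH and CHO) | C=C1C[C@]2([C@@H](CO)C=O)C[C@@]1(O[Si](C)(C)C(C)(C)C)CC[C@H]2CC(=O)OCC[Si](C)(C)C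
F11 | step 12 | benzyl ether aldehyde (C6 bears CH2OBn and CHO) | C=C1C[C@]2([C@@H](COCc3ccccc3)C=O)C[C@@]1(O[Si](C)(C)C(C)(C)C)CC[C@H]2CC(=O)OCC[Si](C)(C)C
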